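**Plan**

- Cuts, in retrosynthetic order: the acid and the 7‑OH are unmasked last (methyl ester, benzyl ether); then the aryl–vinyl bond at C5 (Heck); then C3–C3a of the dihydrofuran, traced back to C4–C4a of a flavanone; then the C2–aryl bond of that flavanone (conjugate arylation of a chromone built from an o‑hydroxyacetophenone).
- Enabling feature: on the dihydrofuran ring, O1–C2(aryl) sits next to a C3 that carries a one‑carbon oxygenated arm (CH2OH). This is a ring‑contracted flavanone: the ketone carbon C4 becomes the exocyclic carbon once ring‑A carbon C4a (later C3a) moves from C4 to C3.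
- Forward order: ring A (benzylated, brominated acetophenone) → pyranone ring (chromone) → C2 aryl group → contraction to the dihydrofuran ester → CH2OH → acrylate at C5 → deprotection.
- Stereochemistry: C2 from ligand‑controlled conjugate arylation of the flat chromone; C3 from substrate control in the rearrangement (anti attack, inversion, trans‑ester thermodynamics); the E alkene from the Heck reaction.

Key step: step 5

Remark: (S)‑t‑BuPyOx is taken to deliver the 2R flavanone, by analogy with the enone face it selects on 3‑substituted cyclohexenones; if the sense proves opposite, the (R)‑ligand is used with nothing else changed.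

**Step 1**
Reactants: 1 1‑(2,3‑dihydroxyphenyl)ethan‑1‑one (2',3'‑dihydroxyacetophenone)
Product: 2 1‑[3‑(benzyloxy)‑2‑hydroxyphenyl]ethan‑1‑one
Conditions: NaH (2.1 equiv), DMSO, 20 °C; BnBr (1.0 equiv); then 1 M HCl
Reagents that add atoms: benzyl bromide, BrCc1ccccc1
Why: Williamson etherification of the dianion, in which the second‑formed 3'‑phenoxide, neither conjugated to nor chelated by the acetyl group, is the more nucleophilic oxygen and should take up the single equivalent of benzyl bromide.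

**Step 2**
Reactants: 2 1‑[3‑(benzyloxy)‑2‑hydroxyphenyl]ethan‑1‑one
Product: 3 1‑[3‑(benzyloxy)‑5‑bromo‑2‑hydroxyphenyl]ethan‑1‑one
Conditions: NBS (1.05 equiv), MeCN, 0 °C to rt
Reagents that add atoms: N‑bromosuccinimide, O=C1CCC(=O)N1Br
Why: Electrophilic aromatic bromination para to the free phenol, the position activated by the hydroxyl group and meta to the deactivating acetyl group, as in the bromination of o‑vanillin‑type phenols.

**Step 3**
Reactants: 3 1‑[3‑(benzyloxy)‑5‑bromo‑2‑hydroxyphenyl]ethan‑1‑one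
Product: 5 8‑(benzyloxy)‑6‑bromo‑4H‑chromen‑4‑one, via enaminone 4 (not isolated)
Conditions: Me2NCH(OMe)2 (2 equiv), toluene, 100 °C; evaporate; conc. HCl, CH2Cl2, 40 °C
Reagents that add atoms: N,N‑dimethylformamide dimethyl acetal, COC(OC)N(C)C
Why: Enaminone route to chromones: condensation of the methyl ketone with the formamide acetal, then acid‑promoted 6‑endo‑trig addition of the phenol to the vinylogous amide with loss of dimethylamine closes the pyranone.

**Step 4**
Reactants: 5 8‑(benzyloxy)‑6‑bromo‑4H‑chromen‑4‑one; 6 3,4‑dimethoxyphenylboronic acid (2 equiv)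
Product: 7 (2R)‑8‑(benzyloxy)‑6‑bromo‑2‑(3,4‑dimethoxyphenyl)chroman‑4‑one
Conditions: Pd(OCOCF3)2 (5 mol %), (S)‑t‑BuPyOx (6 mol %), NH4PF6 (30 mol %), H2O (5 equiv), ClCH2CH2Cl, 60 °C
Reagents that add atoms: none
Why: Catalytic asymmetric conjugate arylation of a chromone with an arylboronic acid under cationic divalent palladium/pyridine‑oxazoline catalysis, in which the ligand selects the enone face and so sets C2, while the aryl bromide survives because no zerovalent palladium is generated.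

**Step 5**
Reactants: 7 (2R)‑8‑(benzyloxy)‑6‑bromo‑2‑(3,4‑dimethoxyphenyl)chroman‑4‑one
Product: 11 methyl (2R,3R)‑7‑(benzyloxy)‑5‑bromo‑2‑(3,4‑dimethoxyphenyl)‑2,3‑dihydro‑1‑benzofuran‑3‑carboxylate (trans), via enol ether 8 (not isolated), via trans iodanyl ketal 9 (not isolated), via trimethyl orthoester 10 (not isolated)
Conditions: PhI(OAc)2 (1.2 equiv), conc. H2SO4, HC(OMe)3, 0 °C to rt; then H2O
Reagents that add atoms: trimethyl orthoformate, COC(OC)OC; water, O
Why: Under acid the orthoformate turns ketone 7 into enol ether 8, whose C3 attacks PhI(OAc)2 on the face opposite the 2‑aryl group; methanol capture gives the trans iodanyl ketal 9, and as iodobenzene departs ring‑A carbon C4a shifts from C4 to C3, the resulting dimethoxycarbenium ion being trapped as orthoester 10 and hydrolysed to ester 11 on aqueous quench. This is the known hypervalent‑iodine oxidative ring contraction of flavanones to trans‑2‑aryl‑2,3‑dihydrobenzofuran‑3‑carboxylates, a semipinacol‑type oxidative 1,2‑aryl shift of an aryl ketone. The dihydrofuran ring arises by contraction and not by cyclisation: C3–C3a forms as C4–C4a breaks, and O1–C2 and the O1–aryl bond are carried over intact. C3 is set by substrate control, since iodine enters trans to the C2 aryl group and is displaced with inversion by the migrating carbon, which places the ester carbon trans to the aryl group; the epimerisable ester centre would relax to the same trans isomer, and C2 is not involved. The step needs migration of the ring‑A carbon in preference to the 2‑aryl group, to hydride loss (flavone) and to attack of the oxidant on the dimethoxyarene; with the aryl and iodanyl groups both pseudo‑equatorial the C4–C4a bond is antiperiplanar to C3–I while the C2–aryl bond is gauche, the migrating carbon is activated by the ortho ring oxygen, and the enol ether is far more nucleophilic than the veratryl ring.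

**Step 6**
Reactants: 11 methyl (2R,3R)‑7‑(benzyloxy)‑5‑bromo‑2‑(3,4‑dimethoxyphenyl)‑2,3‑dihydro‑1‑benzofuran‑3‑carboxylate
Product: 13 [(2R,3S)‑7‑(benzyloxy)‑5‑bromo‑2‑(3,4‑dimethoxyphenyl)‑2,3‑dihydro‑1‑benzofuran‑3‑yl]methanol, via 3‑carbaldehyde 12 (not isolated)
Conditions: i‑Bu2AlH (3 equiv), CH2Cl2, −78 to 0 °C; aq. Rochelle salt
Reagents that add atoms: none
Why: Ester reduction with a non‑basic aluminium hydride at low temperature, which avoids enolisation at C3 (and with it β‑elimination of the aryloxide) and leaves the aryl bromide and benzyl ether untouched; no stereocentre is affected, the C3 descriptor changing to S only through the priority rules.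

**Step 7**
Reactants: 13 [(2R,3S)‑7‑(benzyloxy)‑5‑bromo‑2‑(3,4‑dimethoxyphenyl)‑2,3‑dihydro‑1‑benzofuran‑3‑yl]methanol; 14 methyl acrylate (3 equiv)
Product: 15 methyl (2E)‑3‑[(2R,3S)‑7‑(benzyloxy)‑2‑(3,4‑dimethoxyphenyl)‑3‑(hydroxymethyl)‑2,3‑dihydro‑1‑benzofuran‑5‑yl]prop‑2‑enoate
Conditions: Pd(OAc)2 (5 mol %), P(o‑tol)3 (10 mol %), Et3N, DMF, 100 °C
Reagents that add atoms: none
Why: Mizoroki–Heck reaction, in which zerovalent palladium formed in situ inserts into the aryl C–Br bond and syn‑carbopalladation of the acrylate followed by syn‑β‑hydride elimination gives the E‑cinnamate, the free primary alcohol and the benzyl ether being inert.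

**Step 8**
Reactants: 15 methyl (2E)‑3‑[(2R,3S)‑7‑(benzyloxy)‑2‑(3,4‑dimethoxyphenyl)‑3‑(hydroxymethyl)‑2,3‑dihydro‑1‑benzofuran‑5‑yl]prop‑2‑enoate
Product: 16 methyl (2E)‑3‑[(2R,3S)‑2‑(3,4‑dimethoxyphenyl)‑7‑hydroxy‑3‑(hydroxymethyl)‑2,3‑dihydro‑1‑benzofuran‑5‑yl]prop‑2‑enoate
Conditions: BCl3 (3 equiv), C6HMe5 (5 equiv), CH2Cl2, −78 °C; then H2O
Reagents that add atoms: none
Why: Lewis‑acid debenzylation of an aryl benzyl ether with pentamethylbenzene as a non‑basic benzyl‑cation scavenger, which at −78 °C spares aryl methyl ethers, the enoate and the alkene; any reversible opening of the C2–O1 bond should re‑close to the favoured trans ring because C3 keeps its configuration.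

**Step 9**
Reactants: 16 methyl (2E)‑3‑[(2R,3S)‑2‑(3,4‑dimethoxyphenyl)‑7‑hydroxy‑3‑(hydroxymethyl)‑2,3‑dihydro‑1‑benzofuran‑5‑yl]prop‑2‑enoate
Product: 17 (2E)‑3‑[(2R,3S)‑2‑(3,4‑dimethoxyphenyl)‑7‑hydroxy‑3‑(hydroxymethyl)‑2,3‑dihydro‑1‑benzofuran‑5‑yl]prop‑2‑enoic acid
Conditions: LiOH·H2O (5 equiv), THF/MeOH/H2O, rt; then 1 M HCl to pH 2–3
Reagents that add atoms: lithium hydroxide, [Li+].[OH-]
Why: Saponification of the methyl cinnamate followed by acidification, with no base‑labile site left because C3 no longer bears a hydrogen α to a carbonyl group.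

**Compound list**

1 | 1‑(2,3‑dihydroxyphenyl)ethan‑1‑one | CC(=O)c1cccc(O)c1O | starting material
2 | 1‑[3‑(benzyloxy)‑2‑hydroxyphenyl]ethan‑1‑one | CC(=O)c1cccc(OCc2ccccc2)c1O | intermediate
3 | 1‑[3‑(benzyloxy)‑5‑bromo‑2‑hydroxyphenyl]ethan‑1‑one | CC(=O)c1cc(Br)cc(OCc2ccccc2)c1O | intermediate
4 | (2E)‑1‑[3‑(benzyloxy)‑5‑bromo‑2‑hydroxyphenyl]‑3‑(dimethylamino)prop‑2‑en‑1‑one | CN(C)/C=C/C(=O)c1cc(Br)cc(OCc2ccccc2)c1O | intermediate
5 | 8‑(benzyloxy)‑6‑bromo‑4H‑chromen‑4‑one | O=c1ccoc2c(OCc3ccccc3)cc(Br)cc12 | intermediate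
6 | 3,4‑dimethoxyphenylboronic acid | COc1ccc(B(O)O)cc1OC | starting material
7 | (2R)‑8‑(benzyloxy)‑6‑bromo‑2‑(3,4‑dimethoxyphenyl)chroman‑4‑one | COc1ccc([C@H]2CC(=O)c3cc(Br)cc(OCc4ccccc4)c3O2)cc1OC | intermediate
8 | (2R)‑8‑(benzyloxy)‑6‑bromo‑2‑(3,4‑dimethoxyphenyl)‑4‑methoxy‑2H‑chromene | COc1ccc([C@H]2C=C(OC)c3cc(Br)cc(OCc4ccccc4)c3O2)cc1OC | intermediate
9 | (2S,3S)‑3‑[acetoxy(phenyl)‑λ3‑iodanyl]‑8‑(benzyloxy)‑6‑bromo‑2‑(3,4‑dimethoxyphenyl)‑4,4‑dimethoxychromane (2,3‑trans; same spatial arrangement at C2 as in 7) | COc1ccc([C@H]2[C@H](I(OC(C)=O)c5ccccc5)C(OC)(OC)c3cc(Br)cc(OCc4ccccc4)c3O2)cc1OC | intermediate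
10 | (2R,3R)‑7‑(benzyloxy)‑5‑bromo‑2‑(3,4‑dimethoxyphenyl)‑3‑(trimethoxymethyl)‑2,3‑dihydro‑1‑benzofuran | COc1ccc([C@@H]2Oc3c(OCc4ccccc4)cc(Br)cc3[C@H]2C(OC)(OC)OC)cc1OC | intermediate
11 | methyl (2R,3R)‑7‑(benzyloxy)‑5‑bromo‑2‑(3,4‑dimethoxyphenyl)‑2,3‑dihydro‑1‑benzofuran‑3‑carboxylate (trans) | COc1ccc([C@@H]2Oc3c(OCc4ccccc4)cc(Br)cc3[C@H]2C(=O)OC)cc1OC | intermediate
12 | (2R,3R)‑7‑(benzyloxy)‑5‑bromo‑2‑(3,4‑dimethoxyphenyl)‑2,3‑dihydro‑1‑benzofuran‑3‑carbaldehyde | COc1ccc([C@@H]2Oc3c(OCc4ccccc4)cc(Br)cc3[C@H]2C=O)cc1OC | intermediate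
13 | [(2R,3S)‑7‑(benzyloxy)‑5‑bromo‑2‑(3,4‑dimethoxyphenyl)‑2,3‑dihydro‑1‑benzofuran‑3‑yl]methanol | COc1ccc([C@@H]2Oc3c(OCc4ccccc4)cc(Br)cc3[C@H]2CO)cc1OC | intermediate
14 | methyl acrylate | C=CC(=O)OC | starting material
15 | methyl (2E)‑3‑[(2R,3S)‑7‑(benzyloxy)‑2‑(3,4‑dimethoxyphenyl)‑3‑(hydroxymethyl)‑2,3‑dihydro‑1‑benzofuran‑5‑yl]prop‑2‑enoate | COc1ccc([C@@H]2Oc3c(OCc4ccccc4)cc(/C=C/C(=O)OC)cc3[C@H]2CO)cc1OC | intermediate
16 | methyl (2E)‑3‑[(2R,3S)‑2‑(3,4‑dimethoxyphenyl)‑7‑hydroxy‑3‑(hydroxymethyl)‑2,3‑dihydro‑1‑benzofuran‑5‑yl]prop‑2‑enoate | COc1ccc([C@@H]2Oc3c(O)cc(/C=C/C(=O)OC)cc3[C@H]2CO)cc1OC | intermediate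
17 | (2E)‑3‑[(2R,3S)‑2‑(3,4‑dimethoxyphenyl)‑7‑hydroxy‑3‑(hydroxymethyl)‑2,3‑dihydro‑1‑benzofuran‑5‑yl]prop‑2‑enoic acid | COc1ccc([C@@H]2Oc3c(O)cc(/C=C/C(=O)O)cc3[C@H]2CO)cc1OC | target

**Step count and risks**

Total: 9 steps. Longest linear sequence: 9 steps (1 to 17).

Steps most likely to fail:

Step 5. The rearrangement could be diverted by migration of the electron‑rich 2‑aryl group instead of the ring‑A carbon, by dehydrogenation of the pyranone, by attack of the oxidant on the dimethoxyarene, or by partial racemisation through acid‑induced opening of the pyranone ring. The fallback keeps the same 1,2‑shift but triggers it from a carbene precursor; it sets out from 7 and returns at 11. Deprotonation of 7 with LiN(SiMe3)2 in THF at −78 °C and acylation with CF3CO2CH2CF3 would give the 3‑trifluoroacetyl ketone F1. Detrifluoroacetylative diazo transfer with MsN3 and Et3N in MeCN would give the 3‑diazo ketone F2. Irradiation at 365 nm in MeOH/THF should induce Wolff rearrangement, the ring‑A carbon moving from C4 to C3 as nitrogen leaves, to give the ketene F3. Methanol would capture it, largely as the cis ester F4 by protonation anti to the aryl group, and NaOMe in MeOH at rt would then equilibrate the mixture to the trans ester 11.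

Step 4. The 8‑alkoxy chromone may give insufficient enantioselectivity or conversion, and the electron‑rich boronic acid may protodeboronate. The fallback builds the flavanone by oxa‑Michael closure and resolves it; it sets out from 3 and returns at 7. Claisen–Schmidt condensation of 3 with 3,4‑dimethoxybenzaldehyde (KOH, EtOH, rt) would give the 2'‑hydroxychalcone F5, and NaOAc in refluxing EtOH would close it to the racemic flavanone F6. Kinetic resolution by asymmetric transfer hydrogenation with RuCl[(S,S)‑TsDPEN](p‑cymene) and HCO2H/Et3N, stopped near half conversion, is expected to reduce the 2S enantiomer to the cis‑flavan‑4‑ol F7 and leave the 2R ketone 7 for chromatographic recovery.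

Step 8. The Lewis acid may ionise the C2–O1 bond, a p‑alkoxybenzylic aryl ether, leading to epimerisation at C2 or capture of the opened cation by the scavenger, and may partly cleave the methyl ethers. The fallback avoids any Lewis acid by removing the benzyl group by hydrogenolysis before the alkene exists; it sets out from 13 and rejoins the route at the target 17. Bromine–lithium exchange on 13 (n‑BuLi, 2.2 equiv, THF, −78 °C) and quenching with DMF would give the 5‑carbaldehyde F8. Hydrogenolysis (H2, 1 atm, palladium on carbon, EtOAc, rt, stopped after one equivalent) would give the hydroxy aldehyde F9. Knoevenagel–Doebner condensation with malonic acid in pyridine with catalytic piperidine at 90 °C would pass through the arylidenemalonic acid F10, which decarboxylates to the E‑acid 17.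

**Further compounds**

F1 | step 5 | (2R)‑8‑(benzyloxy)‑6‑bromo‑2‑(3,4‑dimethoxyphenyl)‑3‑(trifluoroacetyl)chroman‑4‑one (C3 epimers/enol) | COc1ccc([C@H]2C(C(=O)C(F)(F)F)C(=O)c3cc(Br)cc(OCc4ccccc4)c3O2)cc1OC
F2 | step 5 | (2S)‑8‑(benzyloxy)‑6‑bromo‑3‑diazo‑2‑(3,4‑dimethoxyphenyl)chroman‑4‑one (same spatial arrangement at C2 as in 7) | COc1ccc([C@H]2C(=[N+]=[N-])C(=O)c3cc(Br)cc(OCc4ccccc4)c3O2)cc1OC
F3 | step 5 | [(2S)‑7‑(benzyloxy)‑5‑bromo‑2‑(3,4‑dimethoxyphenyl)‑1‑benzofuran‑3(2H)‑ylidene]methanone (ketene; same spatial arrangement at C2 as in 11) | COc1ccc([C@@H]2Oc3c(OCc4ccccc4)cc(Br)cc3C2=C=O)cc1OC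
F4 | step 5 | methyl (2R,3S)‑7‑(benzyloxy)‑5‑bromo‑2‑(3,4‑dimethoxyphenyl)‑2,3‑dihydro‑1‑benzofuran‑3‑carboxylate (cis) | COc1ccc([C@@H]2Oc3c(OCc4ccccc4)cc(Br)cc3[C@@H]2C(=O)OC)cc1OC
F5 | step 4 | (2E)‑1‑[3‑(benzyloxy)‑5‑bromo‑2‑hydroxyphenyl]‑3‑(3,4‑dimethoxyphenyl)prop‑2‑en‑1‑one | COc1ccc(/C=C/C(=O)c2cc(Br)cc(OCc3ccccc3)c2O)cc1OC
F6 | step 4 | rac‑8‑(benzyloxy)‑6‑bromo‑2‑(3,4‑dimethoxyphenyl)chroman‑4‑one | COc1ccc(C2CC(=O)c3cc(Br)cc(OCc4ccccc4)c3O2)cc1OC
F7 | step 4 | (2S,4S)‑8‑(benzyloxy)‑6‑bromo‑2‑(3,4‑dimethoxyphenyl)chroman‑4‑ol (cis) | COc1ccc([C@@H]2C[C@H](O)c3cc(Br)cc(OCc4ccccc4)c3O2)cc1OC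
F8 | step 8 | (2R,3S)‑7‑(benzyloxy)‑2‑(3,4‑dimethoxyphenyl)‑3‑(hydroxymethyl)‑2,3‑dihydro‑1‑benzofuran‑5‑carbaldehyde | COc1ccc([C@@H]2Oc3c(OCc4ccccc4)cc(C=O)cc3[C@H]2CO)cc1OC
F9 | step 8 | (2R,3S)‑2‑(3,4‑dimethoxyphenyl)‑7‑hydroxy‑3‑(hydroxymethyl)‑2,3‑dihydro‑1‑benzofuran‑5‑carbaldehyde | COc1ccc([C@@H]2Oc3c(O)cc(C=O)cc3[C@H]2CO)cc1OC
F10 | step 8 | 2‑{[(2R,3S)‑2‑(3,4‑dimethoxyphenyl)‑7‑hydroxy‑3‑(hydroxymethyl)‑2,3‑dihydro‑1‑benzofuran‑5‑yl]methylidene}propanedioic acid | COc1ccc([C@@H]2Oc3c(O)cc(C=C(C(=O)O)C(=O)O)cc3[C@H]2CO)cc1OC
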